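**Retrosynthetic overview**
1. Numbering: cyclohexene C1 (CH bearing C7H2–OAr), C2 (=C–CH3), C3 (=CH), C4 (CH2), C5 (CH–O-isovaleryl), C6 (CMe2). The target is (1S,5R), with the C1 and C5 substituents cis.
2. Governing feature: the carbocycle is the only ring to build. Its isolated trisubstituted C2=C3 alkene lies next to the tertiary allylic C1–H and could drift to C1=C2 or to the exocyclic position under acid or base, so the alkene is created in the ring closure itself.
3. Disconnections: C7–OAr (Mitsunobu; umbelliferone brings the coumarin bicycle intact) ⇒ C2=C3 (ring-closing metathesis of acyclic 1,7-diene 17, the sole ring formation) ⇒ C4–C5 (allylboration, sets C5) ⇒ C1–C6 (isobutyrate Ireland–Claisen, sets C1 and installs CMe2).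
4. Chirality enters twice and independently: a CBS-derived carbinol centre is relayed to C1, and a pinene-derived allylborane sets C5. O5 receives the isovalerate of the target before ring closure, so PMB on O7 is the only protecting group.

Key step: step 9

Remark: 1 and 2 are treated as catalogue compounds. Sign labels for Ipc allylboranes are used inconsistently, so the boron reagent is defined by its source: (+)-Ipc2BOMe here is the (−)-α-pinene-derived borinate that gives (+)-isopinocampheol on oxidation.

**Step 1**
Reactants: 1 2-[(4-methoxybenzyl)oxy]acetaldehyde; 2 3-(triphenylphosphoranylidene)butan-2-one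
Product: 3 (3E)-5-[(4-methoxybenzyl)oxy]-3-methylpent-3-en-2-one
Conditions: PhMe, 90 °C
Reagents that add atoms: none
Why: Wittig olefination with a stabilised, α-branched keto ylide should place the CH2OPMB group trans to the acetyl group, which fixes the E geometry on which the later chirality transfer depends.

**Step 2**
Reactants: 3 (3E)-5-[(4-methoxybenzyl)oxy]-3-methylpent-3-en-2-one
Product: 4 (2R,3E)-5-[(4-methoxybenzyl)oxy]-3-methylpent-3-en-2-ol
Conditions: (S)-Me-CBS (15 mol %), BH3·SMe2, THF, −30 °C; MeOH, then aq NH4Cl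
Reagents that add atoms: none
Why: In the Corey–Bakshi–Shibata reduction the ketone binds the oxazaborolidine boron with the α-branched alkenyl group as the large substituent and methyl as the small one, so hydride should reach the Si face and give the (R)-carbinol, the same sense as acetophenone to (R)-1-phenylethanol with the (S)-catalyst.

**Step 3**
Reactants: 4 (2R,3E)-5-[(4-methoxybenzyl)oxy]-3-methylpent-3-en-2-ol; 5 isobutyryl chloride
Product: 6 (2R,3E)-5-[(4-methoxybenzyl)oxy]-3-methylpent-3-en-2-yl 2-methylpropanoate
Conditions: pyridine, DMAP (cat.), CH2Cl2, 0 °C → rt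
Reagents that add atoms: none
Why: DMAP-catalysed O-acylation leaves the C–O bond of the carbinol intact, so the (R) centre and the E alkene carry over unchanged.

**Step 4**
Reactants: 6 (2R,3E)-5-[(4-methoxybenzyl)oxy]-3-methylpent-3-en-2-yl 2-methylpropanoate
Product: 9 (3S,4E)-3-{[(4-methoxybenzyl)oxy]methyl}-2,2,4-trimethylhex-4-enoic acid, via trimethylsilyl ketene acetal 7 (not isolated), via trimethylsilyl ester 8 (not isolated)
Conditions: LDA, THF, −78 °C; TMSCl, −78 °C → rt, then 60 °C; 1 M HCl work-up
Reagents that add atoms: chlorotrimethylsilane, C[Si](C)(C)Cl (its silyl group stands only in 7 and 8 and is lost on work-up)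
Why: In this Ireland–Claisen rearrangement the ketene acetal terminus carries two identical methyl groups, so enolate geometry and chair-versus-boat play no role, and the suprafacial [3,3] shift with the carbinol methyl pseudo-equatorial should relay the (R) C–O centre into the new C1–C6 bond, giving (S)-C1, the C6 quaternary carbon and the (E)-alkene.

**Step 5**
Reactants: 9 (3S,4E)-3-{[(4-methoxybenzyl)oxy]methyl}-2,2,4-trimethylhex-4-enoic acid
Product: 10 (3S,4E)-3-{[(4-methoxybenzyl)oxy]methyl}-2,2,4-trimethylhex-4-en-1-ol
Conditions: LiAlH4, THF, 0 °C → reflux; Fieser work-up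
Reagents that add atoms: none
Why: Aluminium hydride reduction takes the hindered α-quaternary acid to the neopentyl alcohol, while the PMB ether and the isolated alkene are inert and C1, not being α to the carbonyl, cannot epimerise.

**Step 6**
Reactants: 10 (3S,4E)-3-{[(4-methoxybenzyl)oxy]methyl}-2,2,4-trimethylhex-4-en-1-ol
Product: 11 (3S,4E)-3-{[(4-methoxybenzyl)oxy]methyl}-2,2,4-trimethylhex-4-enal
Conditions: Dess–Martin periodinane, CH2Cl2, 0 °C → rt
Reagents that add atoms: none
Why: Dess–Martin oxidation stops at the aldehyde under near-neutral conditions, and the product has no α-hydrogen, so neither enolisation nor epimerisation can follow.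

**Step 7**
Reactants: 11 (3S,4E)-3-{[(4-methoxybenzyl)oxy]methyl}-2,2,4-trimethylhex-4-enal; 12 allylmagnesium bromide
Product: 15 (4R,6S,7E)-6-{[(4-methoxybenzyl)oxy]methyl}-5,5,7-trimethylnona-1,7-dien-4-ol, via allylborane 13 (not isolated), via borinic ester 14 (not isolated)
Conditions: (+)-Ipc2BOMe, 12, Et2O, 0 °C → rt; then 11, Et2O, −100 → −78 °C; 3 M NaOH, 30% H2O2, rt → reflux
Reagents that add atoms: (+)-B-methoxydiisopinocampheylborane, COB([C@H]1C[C@H]2C[C@@H]([C@@H]1C)C2(C)C)[C@H]1C[C@H]2C[C@@H]([C@@H]1C)C2(C)C (its Ipc2B unit stands only in 13 and 14)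
Why: In the Brown asymmetric allylboration, which runs through a chair Zimmerman–Traxler transition state, the (−)-α-pinene-derived ligands should direct the allyl group to the Re face of the α-quaternary aldehyde (the sense established for pivalaldehyde) and set (R)-C5 under reagent control, while any material of the wrong C1 series becomes a separable diastereomer.

**Step 8**
Reactants: 15 (4R,6S,7E)-6-{[(4-methoxybenzyl)oxy]methyl}-5,5,7-trimethylnona-1,7-dien-4-ol; 16 isovaleryl chloride (3-methylbutanoyl chloride)
Product: 17 (4R,6S,7E)-6-{[(4-methoxybenzyl)oxy]methyl}-5,5,7-trimethylnona-1,7-dien-4-yl 3-methylbutanoate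
Conditions: pyridine, DMAP, CH2Cl2, 0 → 40 °C
Reagents that add atoms: none
Why: DMAP-catalysed acylation of the hindered secondary alcohol installs the ester of the target without touching the C5–O bond, and this ester tolerates metathesis, DDQ and Mitsunobu conditions, so O5 needs no protecting group.

**Step 9**
Reactants: 17 (4R,6S,7E)-6-{[(4-methoxybenzyl)oxy]methyl}-5,5,7-trimethylnona-1,7-dien-4-yl 3-methylbutanoate
Product: 18 (1R,5S)-5-{[(4-methoxybenzyl)oxy]methyl}-4,6,6-trimethylcyclohex-3-en-1-yl 3-methylbutanoate
Conditions: Grubbs II (5 mol %), 1,4-benzoquinone (10 mol %), CH2Cl2 (5 mM), reflux, Ar sparge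
Reagents that add atoms: none
Why: The ruthenium carbene first exchanges with the unhindered vinyl group to give the C3 alkylidene, which adds [2+2] across the tethered (E)-C2=CH(CH3) alkene with C3 bonding to C2; cycloreversion of the ruthenacyclobutane releases the C2=C3 ring alkene and a ruthenium ethylidene, which leaves as propene on meeting the CH2 terminus of the next substrate molecule. This is ordinary ring-closing metathesis of a 1,7-diene to a trisubstituted cyclohexene, for which NHC-ligated ruthenium carbenes are the standard catalysts, also where the internal partner is trisubstituted and an alkene larger than ethene is expelled. The one ring closes as a six-membered carbocycle through C2=C3 bond formation, and the C6 gem-dimethyl group flanked by branched C1 and C5 favours the folded conformer (Thorpe–Ingold effect). No stereocentre is created: C1 and C5 stay outside the metallacycle and are not acidic under these neutral conditions, so both configurations carry over, and the E geometry of the acyclic alkene disappears with the propene. The selectivity required is cyclisation over vinyl–vinyl oligomerisation and freedom from ruthenium hydride alkene migration, secured by high dilution, removal of propene in the argon stream and benzoquinone as hydride scavenger, while any dimer remains metathesis-active and can re-enter the cycle. Because the new double bond can only join the two carbons that already carried alkenes, it cannot appear at C1=C2 or exocyclic.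

**Step 10**
Reactants: 18 (1R,5S)-5-{[(4-methoxybenzyl)oxy]methyl}-4,6,6-trimethylcyclohex-3-en-1-yl 3-methylbutanoate
Product: 19 (1R,5S)-5-(hydroxymethyl)-4,6,6-trimethylcyclohex-3-en-1-yl 3-methylbutanoate
Conditions: DDQ, CH2Cl2/pH 7 buffer (10:1), 0 °C
Reagents that add atoms: none
Why: Oxidative PMB cleavage proceeds by hydride abstraction from the electron-rich benzylic position and hydrolysis of the oxocarbenium ion, leaving the isolated alkene and the ester alone, and the neutral buffer disfavours an O5→O7 acyl shift, which would need a seven-membered cyclic intermediate.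

**Step 11**
Reactants: 19 (1R,5S)-5-(hydroxymethyl)-4,6,6-trimethylcyclohex-3-en-1-yl 3-methylbutanoate; 20 umbelliferone (7-hydroxycoumarin)
Product: 21 (1R,5S)-4,6,6-trimethyl-5-{[(2-oxo-2H-chromen-7-yl)oxy]methyl}cyclohex-3-en-1-yl 3-methylbutanoate (target)
Conditions: PPh3, DIAD, THF, 0 °C → rt
Reagents that add atoms: none
Why: In the Mitsunobu etherification the acidic phenol protonates the betaine and its phenoxide displaces the oxyphosphonium group at primary C7 by SN2, so no stereocentre is involved and the lactone, ester and alkene are untouched under neutral conditions.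

**Compound list**
1 | 2-[(4-methoxybenzyl)oxy]acetaldehyde | COc1ccc(COCC=O)cc1 | starting material
2 | 3-(triphenylphosphoranylidene)butan-2-one | CC(=O)C(C)=P(c1ccccc1)(c1ccccc1)c1ccccc1 | starting material
3 | (3E)-5-[(4-methoxybenzyl)oxy]-3-methylpent-3-en-2-one | CC(=O)/C(C)=C/COCc1ccc(OC)cc1 | intermediate
4 | (2R,3E)-5-[(4-methoxybenzyl)oxy]-3-methylpent-3-en-2-ol | C[C@@H](O)/C(C)=C/COCc1ccc(OC)cc1 | intermediate
5 | isobutyryl chloride | CC(C)C(Cl)=O | starting material
6 | (2R,3E)-5-[(4-methoxybenzyl)oxy]-3-methylpent-3-en-2-yl 2-methylpropanoate | C[C@@H](OC(=O)C(C)C)/C(C)=C/COCc1ccc(OC)cc1 | intermediate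
7 | trimethylsilyl ketene acetal of 6 | C[C@@H](OC(O[Si](C)(C)C)=C(C)C)/C(C)=C/COCc1ccc(OC)cc1 | intermediate
8 | trimethylsilyl (3S,4E)-3-{[(4-methoxybenzyl)oxy]methyl}-2,2,4-trimethylhex-4-enoate | C/C=C(\C)[C@H](COCc1ccc(OC)cc1)C(C)(C)C(=O)O[Si](C)(C)C | intermediate
9 | (3S,4E)-3-{[(4-methoxybenzyl)oxy]methyl}-2,2,4-trimethylhex-4-enoic acid | C/C=C(\C)[C@H](COCc1ccc(OC)cc1)C(C)(C)C(=O)O | intermediate
10 | (3S,4E)-3-{[(4-methoxybenzyl)oxy]methyl}-2,2,4-trimethylhex-4-en-1-ol | C/C=C(\C)[C@H](COCc1ccc(OC)cc1)C(C)(C)CO | intermediate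
11 | (3S,4E)-3-{[(4-methoxybenzyl)oxy]methyl}-2,2,4-trimethylhex-4-enal | C/C=C(\C)[C@H](COCc1ccc(OC)cc1)C(C)(C)C=O | intermediate
12 | allylmagnesium bromide | C=CC[Mg]Br | starting material
13 | B-allyldiisopinocampheylborane, (−)-α-pinene series | C=CCB([C@H]1C[C@H]2C[C@@H]([C@@H]1C)C2(C)C)[C@H]1C[C@H]2C[C@@H]([C@@H]1C)C2(C)C | intermediate
14 | diisopinocampheylborinic ester of 15 | C/C=C(\C)[C@H](COCc1ccc(OC)cc1)C(C)(C)[C@H](OB([C@H]1C[C@H]2C[C@@H]([C@@H]1C)C2(C)C)[C@H]1C[C@H]2C[C@@H]([C@@H]1C)C2(C)C)CC=C | intermediate
15 | (4R,6S,7E)-6-{[(4-methoxybenzyl)oxy]methyl}-5,5,7-trimethylnona-1,7-dien-4-ol | C/C=C(\C)[C@H](COCc1ccc(OC)cc1)C(C)(C)[C@H](O)CC=C | intermediate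
16 | isovaleryl chloride | CC(C)CC(=O)Cl | starting material
17 | (4R,6S,7E)-6-{[(4-methoxybenzyl)oxy]methyl}-5,5,7-trimethylnona-1,7-dien-4-yl 3-methylbutanoate | C/C=C(\C)[C@H](COCc1ccc(OC)cc1)C(C)(C)[C@H](OC(=O)CC(C)C)CC=C | intermediate
18 | (1R,5S)-5-{[(4-methoxybenzyl)oxy]methyl}-4,6,6-trimethylcyclohex-3-en-1-yl 3-methylbutanoate | CC1=CC[C@@H](OC(=O)CC(C)C)C(C)(C)[C@H]1COCc1ccc(OC)cc1 | intermediate
19 | (1R,5S)-5-(hydroxymethyl)-4,6,6-trimethylcyclohex-3-en-1-yl 3-methylbutanoate | CC1=CC[C@@H](OC(=O)CC(C)C)C(C)(C)[C@H]1CO | intermediate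
20 | umbelliferone | O=c1ccc2ccc(O)cc2o1 | starting material
21 | (1R,5S)-4,6,6-trimethyl-5-{[(2-oxo-2H-chromen-7-yl)oxy]methyl}cyclohex-3-en-1-yl 3-methylbutanoate | CC1=CC[C@@H](OC(=O)CC(C)C)C(C)(C)[C@H]1COc1ccc2ccc(=O)oc2c1 | target

Total step count: 11
Longest linear sequence: 11 steps (1 → 21)

**Steps most likely to fail**

1. Step 9. The C3 alkylidene may engage the crowded trisubstituted alkene, flanked by tertiary C1 and quaternary C6, too slowly. Vinyl–vinyl oligomerisation and catalyst decay would then outrun ring closure. The fallback sets out from 17 and returns at 18; it trims the internal alkene to a 1,1-disubstituted one before closure.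
   - mCPBA (1 equiv, CH2Cl2, 0 °C) should epoxidise the electron-rich trisubstituted alkene in preference to the vinyl group and give the epoxide F1, whose epoxide diastereomers are of no consequence.
   - Periodic acid in Et2O/THF cleaves it to the methyl ketone F2.
   - Non-basic Lombardo methylenation (Zn, CH2Br2, TiCl4, THF/CH2Cl2) spares the ester, avoids enolisation at C1 and gives the isopropenyl diene F3.
   - Ring-closing metathesis of F3 with the catalyst of step 9 now joins a vinyl group to a 1,1-disubstituted alkene with loss of ethene and gives 18.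

2. Step 4. Creating a quaternary carbon next to a tertiary one may make the [3,3] shift sluggish. Hydrolysis of the ketene acetal could then compete, and leakage through the transition state with an axial carbinol methyl would erode the chirality transfer. The fallback sets out from 4 and returns at 10; it builds the quaternary carbon after the rearrangement instead of during it.
   - Propionyl chloride, pyridine and DMAP convert 4 into the propionate F4.
   - Ireland–Claisen rearrangement (LDA, TMSCl, THF, −78 °C → rt) of the less crowded ketene acetal gives the α-methyl acid F5. C1 is set by the same transfer, and the α-epimers are of no consequence.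
   - TMSCHN2 gives the methyl ester F6.
   - Enolate methylation (LDA, MeI, DMPU, THF, −78 °C) gives the α,α-dimethyl ester F7.
   - LiAlH4 reduces F7 to 10.

3. Step 11. Displacement at the β-branched C7 oxyphosphonium ion may be slow, so that alkylation of the hydrazide or elimination competes with ether formation. The fallback sets out from 19 and returns at 21; it replaces the redox condensation by an isolated sulfonate and a Williamson reaction.
   - MsCl and Et3N in CH2Cl2 at 0 °C give the mesylate F8.
   - F8 is heated with 20 and Cs2CO3 in DMF at 70 °C to give 21.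

**Further compounds**
F1 | step 9 | (4R,6S)-6-(2,3-dimethyloxiran-2-yl)-7-[(4-methoxybenzyl)oxy]-5,5-dimethylhept-1-en-4-yl 3-methylbutanoate | CC1OC1(C)[C@H](COCc1ccc(OC)cc1)C(C)(C)[C@H](OC(=O)CC(C)C)CC=C
F2 | step 9 | (4R,6S)-6-{[(4-methoxybenzyl)oxy]methyl}-5,5-dimethyl-7-oxooct-1-en-4-yl 3-methylbutanoate | CC(=O)[C@H](COCc1ccc(OC)cc1)C(C)(C)[C@H](OC(=O)CC(C)C)CC=C
F3 | step 9 | (4R,6S)-6-{[(4-methoxybenzyl)oxy]methyl}-5,5,7-trimethylocta-1,7-dien-4-yl 3-methylbutanoate | C=C(C)[C@H](COCc1ccc(OC)cc1)C(C)(C)[C@H](OC(=O)CC(C)C)CC=C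
F4 | step 4 | (2R,3E)-5-[(4-methoxybenzyl)oxy]-3-methylpent-3-en-2-yl propanoate | C[C@@H](OC(=O)CC)/C(C)=C/COCc1ccc(OC)cc1
F5 | step 4 | (3R,4E)-3-{[(4-methoxybenzyl)oxy]methyl}-2,4-dimethylhex-4-enoic acid (C2 epimers; same spatial arrangement at C1 as in 9) | C/C=C(\C)[C@H](COCc1ccc(OC)cc1)C(C)C(=O)O
F6 | step 4 | methyl (3R,4E)-3-{[(4-methoxybenzyl)oxy]methyl}-2,4-dimethylhex-4-enoate (C2 epimers) | C/C=C(\C)[C@H](COCc1ccc(OC)cc1)C(C)C(=O)OC
F7 | step 4 | methyl (3S,4E)-3-{[(4-methoxybenzyl)oxy]methyl}-2,2,4-trimethylhex-4-enoate | C/C=C(\C)[C@H](COCc1ccc(OC)cc1)C(C)(C)C(=O)OC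
F8 | step 11 | (1R,5S)-5-{[(methylsulfonyl)oxy]methyl}-4,6,6-trimethylcyclohex-3-en-1-yl 3-methylbutanoate | CC1=CC[C@@H](OC(=O)CC(C)C)C(C)(C)[C@H]1COS(C)(=O)=O
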